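The numbers in the tables stem from a simulated flask with constants of no real substance.

Set the flask beside the ash run: both charge the same partner, and the flask holds twice the substrate.

| setting | elm | ash | flask |
|---|---|---|---|
| substrate | 0.78 M | 0.39 M | 0.78 M |
| partner | 0.97 M | 1.95 M | 1.95 M |
| remark | run made earlier | run made earlier |  |
| time |  |  | 50 min |

| run | time / min | target / % | substrate / % |
|---|---|---|---|
| elm | 1.00 | 13.9 | 86.3 |
| elm | 3.00 | 21.2 | 76.9 |
| elm | 12.0 | 10.4 | 86.1 |
| elm | 40.0 | 1.2 | 98.8 |
| ash | 1.00 | 25.9 | 74.6 |
| ash | 3.00 | 41.1 | 56.8 |
| ash | 12.0 | 22.9 | 75.5 |
| ash | 40.0 | 0.9 | 96.6 |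

(standard deviation of a reading: 1 percentage point)

- amounts and yields of target count idle adduct and crystals too
- given per volume of solution although it is solid: crystals
- reactions considered so far: crystals <-> target; substrate + partner <-> target; substrate + partner <-> isomer of the product; partner + target <-> idle adduct; partner -> decomposed reagent

- time, not beyond 50 min, at which the flask holds most target
- the amount of target, in percent of the substrate charged, at that time
- earliest time at which at least nineteen twentieths of that best amount are there, in min
- latest time at which they still are, in min

In the first minute ash turned 25.9 % of its substrate into target and elm 13.9 %. That is a ratio of 1.86 against 2.01 in partner charge, so we read the early percent per minute as following the partner charge. Both runs then fall back. At 40.0 min ash reads 0.9 % target and 96.6 % substrate, elm 1.2 % and 98.8 %. We read this as partner decomposing while target reverts to substrate and partner, and we expect the flask to end the same way.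

So the flask should follow ash, peaking near 3.00 min, except that its substrate takes more from the same partner. We reckon this from ash's highest reading:

draw = c(target at peak) / c(partner charged)

ash: 8.22 %

flask, at ash's percent: 16.4 %

This partner draw, the share of the charged partner sitting in target at the peak, one partner per target, leaves the rest undrawn. At one partner charge we scale the peak with that undrawn share:

peak in flask = 41.1 % × 84 percentage points / 92 points = 37.4 %

The forecast gave 37 % at 3.3 min, with a window from 2.1 min to 5 min, from “a flat peak near 3 min at about 36–37%”.

The flask gives 38.6 % at 3.91 min, and holds the asked share of that from 2.62 min to 5.66 min.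

    crystals ⇌ target, rate k1*(cs1 - [target]) while solid is left; crystals form when [target] > cs1 (solubility = 0.230 M, k = 0.670 s⁻¹)
    substrate + partner ⇌ target (K = 0.940 L mol⁻¹, k = 0.00310 L mol⁻¹ s⁻¹)
    substrate + partner ⇌ isomer of the product (K = 1.50 L mol⁻¹, k = 1.30 × 10⁻⁴ L mol⁻¹ s⁻¹)
    partner + target ⇌ idle adduct, settled at all times (K = 1.20 L mol⁻¹)
    partner → decomposed reagent (k = 0.00490 s⁻¹)

The flask stands 1.2 points above our reckoning. The neighbour flask keeps the partner charge but holds 0.20 M of substrate. Its draw at ash's percent is 4.22 %, below ash's 8.22 %, so the same scaling gives 42.9 %. The neighbour reaches 44.2 %, which is 1.3 points above that reckoning and above the flask. At 50.0 min it holds 0.0746 % target, 0.013 % of its partner and 97 % of its substrate.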